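Readings and results are calculated for an exercise, and the scatter is random.

| flask | L | X | remark | time |
|---|---|---|---|---|
| north-east | 33 mM | 34.6 mM | run made earlier |  |
| south-east | 33 mM | 17 mM | run made earlier |  |
| east | 33 mM | 26 mM | run made earlier |  |
| south-west | 16 mM | 34.6 mM | run made earlier |  |
| green | 33 mM | 34.6 mM | everything together at the start | 5.0 d |
| ochre | 33 mM (fed, over 4.0 d) | 34.6 mM | all else is in the flask from the start; the feed brings no volume worth counting | 5.0 d |
| teal | 33 mM | 34.6 mM (fed, over 4.0 d) | all else is in the flask from the start; the feed brings no volume worth counting | 5.0 d |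

- north-east (time / d: J / %, Z / %): 1.25: 23.8, 10.6; 2.50: 23.6, 15.4; 4.00: 24.8, 18.1; 5.00: 23.7, 18.7
- south-east (time / d: J / %, Z / %): 0.625: 11.8, 2.5; 1.67: 16.8, 3.3; 3.00: 16.9, 5.7; 5.00: 18.3, 5.1
- east (time / d: J / %, Z / %): 1.25: 21.5, 6.6; 2.50: 22.2, 9.8; 4.00: 21.6, 11.5; 5.00: 21.1, 11.4
- south-west (time / d: J / %, Z / %): 1.25: 25.7, 19.8; 2.50: 21.6, 34.5; 4.00: 18.2, 45.8; 5.00: 16.8, 47.7

(each reading ± 0.5 percentage points)



1. the flask with the highest share of J in J plus Z ("all alike" if they lie within 1.5 percentage points) (green / ochre / teal / all alike)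
2. share of J in J plus Z at the end, green
3. share of J in J plus Z at the end, ochre
4. share of J in J plus Z at the end, teal

Set side by side, north-east, south-east and east differed in X charged, yet their products at 5.00 d accounted for nearly the same fraction of it when I charged each J 2 X and each Z 3 X:

bill = (2 × J + 3 × Z) × L charged / X charged

north-east 98.7%, south-east 101%, east 97.0%

This X bill, the X paid out as a fraction of X charged, is my stoichiometric cost; south-west, charged less L, reached 81.7%.

To whoever takes the bench: don't wait for more J in green, since north-east J read 23.8% at 1.25 d and 23.7% at 5.00 d. I put green at 55.9%, the north-east share. At a given bill, less J means more Z, and I expected ochre, with L fed in beside the J already made, to fall below green.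

The forecast differed on ochre: 56% green, 61% ochre, 57% teal, ochre highest, on the ground that “X decays while L is scarce”.

The flasks gave green 56.0%, ochre 45.4%, teal 51.6%, with green highest.

    L + X → G + J (k = 2.70 × 10⁻⁴ M⁻¹ s⁻¹)
    X + G ⇌ D, settled at all times (K = 2.20 × 10⁵ M⁻¹)
    X + J → Z (k = 4.30 × 10⁻⁴ M⁻¹ s⁻¹)
    L ⇌ E (K = 1.60, k = 2.30 × 10⁻⁶ s⁻¹)

At 0.412 d green made J 2.60 times faster than it used J up, each step taken net, while ochre at 2.50 d held J 12.0% and Z 12.3%. Ochre's final J 17.6% leaves the north-east bill 22.7% for Z; ochre held Z 21.2%, with 5.67% of its X charge still in the flask.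

For a neighbour of green charged 20 mM of L, with J 20.0% at 5.00 d, the north-east bill gives Z 43.6%, a share of 31.4%. That neighbour gave Z 39.3% and share 33.7%, with 8.84% of its X charge still in the flask.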